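**Retrosynthetic overview**

1. Numbering used for the target and all intermediates: C1 (CH–OAc), C2 (CH2), C3(Me)=C4, C5 (CH2), C6=C7, C8 (ring-fusion CH), C9 (CH carrying the side chain), C10 (lactone C=O), C11 (OCH2), C12 (side-chain CHMe). The route rests on C5 of the nine-membered carbocycle: it is the unsubstituted end of the C3(Me)=C4–C5 allyl unit and is bonded to C6, which lies α to C7, the carbon shared with the γ-lactone and carried as a ketone. C5–C6 is therefore an allylic-alkylation retron.
2. Endgame: the acetate comes from the C1 alcohol (a TBS ether until then); the γ-lactone (second ring, closed last) comes from the C6=C7 enol triflate, CO and the C11 hydroxyl.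
3. First ring: the nine-membered carbocycle, closed at C5–C6 by palladium allyl alkylation of the C6 carbanion of a β-ketosulfone with the C3–C5 allylic carbonate.
4. Acyclic precursor: C6 from methyl phenyl sulfone added to a C7 aldehyde (Nef reaction of CH2NO2); the C3 methyl and C5 by methylalumination/hydroxymethylation of a C3≡C4 alkyne; C1–C2 by catalytic asymmetric propargylation, which sets C1.
5. C8–C9 by organocatalytic Michael addition of (R)-citronellal (C1, C9, C12 and the side chain) to PMBOCH2CH=CHNO2, which sets C8 and C9.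

Key step: step 13

Remark: metal alkoxides, borate esters and similar species that exist only until aqueous work-up are written as their protonated products; intermediates that a second reagent consumes in the same flask carry numbers.

**Route**

Step 1
Reactants: 1 (Z)-but-2-ene-1,4-diol
Product: 2 (Z)-1,4-bis[(4-methoxybenzyl)oxy]but-2-ene
Conditions: NaH, 4-methoxybenzyl chloride, n-Bu4NI (cat.), THF/DMF, 0 °C to rt
Reagents that add atoms: 4-methoxybenzyl chloride, COc1ccc(CCl)cc1
Why: Williamson ether synthesis on both primary allylic alkoxides; no stereocentre is formed.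

Step 2
Reactants: 2 (Z)-1,4-bis[(4-methoxybenzyl)oxy]but-2-ene
Product: 4 2-[(4-methoxybenzyl)oxy]acetaldehyde, via secondary ozonide 3 (not isolated)
Conditions: O3, CH2Cl2, −78 °C; then PPh3, −78 °C to rt
Reagents that add atoms: ozone, [O-][O+]=O
Why: Criegee ozonolysis of the symmetrical cis-alkene and reduction of the ozonide by PPh3 should give two molecules of the aldehyde, the alkene being consumed far faster than the anisyl rings when ozone is dosed to the end point.

Step 3
Reactants: 4 2-[(4-methoxybenzyl)oxy]acetaldehyde; 5 nitromethane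
Product: 6 1-[(4-methoxybenzyl)oxy]-3-nitropropan-2-ol (racemic)
Conditions: MeNO2 (5 equiv), Et3N (0.2 equiv), THF, 0 °C to rt
Reagents that add atoms: none
Why: Henry (nitroaldol) addition of the nitronate to an unhindered aldehyde; the racemic carbinol centre is removed in step 4.

Step 4
Reactants: 6 1-[(4-methoxybenzyl)oxy]-3-nitropropan-2-ol
Product: 8 1-methoxy-4-({[(2E)-3-nitroprop-2-en-1-yl]oxy}methyl)benzene, via mesylate 7 (not isolated)
Conditions: MsCl, Et3N (2.2 equiv), CH2Cl2, −40 to 0 °C
Reagents that add atoms: none
Why: O-mesylation followed by E1cB elimination through the nitronate should give the thermodynamically preferred (E)-nitroalkene under conditions cold and brief enough to avoid base-induced migration of the double bond.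

Step 5
Reactants: 8 (E)-nitroalkene; 9 (R)-citronellal
Product: 10 (2S,3S)-3-{[(4-methoxybenzyl)oxy]methyl}-2-[(2R)-6-methylhept-5-en-2-yl]-4-nitrobutanal
Conditions: 9 (1.5 equiv), (R)-α,α-diphenylprolinol trimethylsilyl ether (10 mol %), 4-nitrophenol (10 mol %), toluene, 0 °C to rt
Reagents that add atoms: none
Why: Enamine-catalysed Michael addition (Hayashi–Jørgensen catalyst) in which the anti-(E)-enamine, shielded on one face by the diphenyl(silyloxy)methyl group, adds to the nitroalkene through the synclinal acyclic transition state, so that the (R)-catalyst should set C9 (S) and C8 (S) in the syn relationship, overriding the remote C12 centre.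

Step 6
Reactants: 10 Michael adduct; 11 allenylboronic acid pinacol ester
Product: 12 (1R,8S,9S,12R)-nitro homopropargylic alcohol
Conditions: 11 (1.5 equiv), (R)-TRIP [(R)-3,3'-bis(2,4,6-triisopropylphenyl)-1,1'-binaphthyl-2,2'-diyl hydrogen phosphate] (10 mol %), 4 Å molecular sieves, toluene, −20 °C; then aq. NaHCO3
Reagents that add atoms: none
Why: Chiral-phosphoric-acid-catalysed allenylboration (SE2' propargylation) through a closed six-membered transition state, in which the (R)-acid should direct the propargyl group to the Re face of the aldehyde and set C1 as R, while the absence of a free Lewis acid avoids carbonyl-ene cyclisation onto the side-chain alkene.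

Step 7
Reactants: 12 nitro homopropargylic alcohol
Product: 13 (1R,8S,9S,12R)-C1 TBS ether
Conditions: TBSOTf (1.3 equiv), 2,6-lutidine (2 equiv), CH2Cl2, −78 to −40 °C
Reagents that add atoms: tert-butyldimethylsilyl triflate, CC(C)(C)[Si](C)(C)OS(=O)(=O)C(F)(F)F
Why: Silylation of the hindered secondary alcohol with the silyl triflate is fast at low temperature, where the weak base does not convert the primary nitro group into a silyl nitronate.

Step 8
Reactants: 13 C1 TBS ether nitro compound
Product: 15 (1R,8R,9S,12R)-C7 aldehyde, via sodium nitronate 14 (not isolated)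
Conditions: NaOMe (1.1 equiv), MeOH, 0 °C; then aq. TiCl3 (4 equiv), NH4OAc buffer (pH about 5), 0 °C to rt; product used crude
Reagents that add atoms: water, O
Why: Reductive Nef reaction (McMurry conditions) in which trivalent titanium reduces the nitronate to the imine, hydrolysed in the buffer to the aldehyde; no nitrile oxide is formed that could add to the C3≡C4 alkyne, and the mildly acidic medium should leave C8, the TBS ether and the PMB ether intact.

Step 9
Reactants: 15 C7 aldehyde; 16 methyl phenyl sulfone
Product: 18 (1R,8R,9S,12R)-β-hydroxysulfone (both C7 epimers), via [(phenylsulfonyl)methyl]lithium 17 (not isolated)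
Conditions: 16 (1.3 equiv), n-BuLi (1.25 equiv), THF, −78 °C; then 15, −78 °C; aq. NH4Cl
Reagents that add atoms: none
Why: 1,2-Addition of the α-sulfonyl carbanion to the aldehyde at −78 °C is faster than enolisation at C8 or deprotonation of the alkyne; the new C7 carbinol centre needs no control because it is oxidised in step 12.

Step 10
Reactants: 18 β-hydroxysulfone
Product: 20 (E)-allylic alcohol diol, via alkenyldimethylalane 19 (not isolated)
Conditions: Me3Al (4 equiv), Cp2ZrCl2 (0.5 equiv), CH2Cl2, 0 °C to rt; then (CH2O)n, 0 °C to rt; aq. potassium sodium tartrate work-up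
Reagents that add atoms: trimethylaluminium, C[Al](C)C; formaldehyde (as paraformaldehyde), C=O
Why: Zirconium-catalysed syn-methylalumination of the terminal alkyne (Negishi carboalumination) places methyl on C3 and aluminium on C4, and hydroxymethylation of the alkenylalane with retention should give the (E)-C3=C4 alkene with C5 attached, the C7 hydroxyl travelling as its aluminium alkoxide and the sulfone and ethers being inert.

Step 11
Reactants: 20 diol
Product: 21 C5 methyl carbonate
Conditions: ClCO2Me (1.2 equiv), pyridine, CH2Cl2, −20 °C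
Reagents that add atoms: methyl chloroformate, COC(Cl)=O
Why: Acylation is selective for the unhindered primary allylic hydroxyl over the C7 carbinol flanked by the C8 branch and the sulfonylmethyl group.

Step 12
Reactants: 21 C5 methyl carbonate
Product: 22 acyclic β-ketosulfone allylic carbonate (1R,8R,9S,12R; 3E)
Conditions: Dess–Martin periodinane (1.5 equiv), NaHCO3, CH2Cl2, 0 °C to rt
Reagents that add atoms: none
Why: Dess–Martin oxidation of the β-hydroxysulfone to the β-ketosulfone under buffered, non-basic conditions that should neither epimerise C8 nor eliminate the C11 ether.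

Step 13
Reactants: 22 acyclic β-ketosulfone allylic carbonate
Product: 23 nine-membered (E)-cycloalkenyl β-ketosulfone (C6 epimers)
Conditions: Pd(PPh3)4 (10 mol %), dppe (12 mol %), THF, 65 °C, syringe-pump addition of 22 (final 0.003 M)
Reagents that add atoms: none
Why: Zerovalent palladium ionises the allylic methyl carbonate with loss of CO2 to an η3-allyl complex of divalent palladium over C3–C5, and the methoxide released deprotonates the β-ketosulfone, the only acidic C–H, so that the soft C6 carbanion attacks C5 on the face opposite the metal; this is the intramolecular Tsuji–Trost allylic alkylation of sulfone-stabilised enolates, a reaction type known to favour medium rings. The nine-membered carbocycle closes by attack on the distal allyl terminus, so that C3, C4 and C5 all become ring atoms and C3=C4 ends endocyclic. The only new stereocentre, C6, is not controlled and needs no control, since the sulfone is removed in step 14 and C6 becomes sp2 in step 15. The step needs C5 over C3 regioselectivity, C- over O-alkylation, retention of the E geometry and cyclisation over oligomerisation: attack at C3 would build a quaternary centre in a seven-membered ring and is sterically disfavoured, an O-allylated enol ether would re-ionise under the catalyst and funnel to the C-alkylated ketone, syn/anti exchange at C3 would require a σ-complex at a tertiary carbon, and high dilution with slow addition suppresses intermolecular alkylation. The essentially neutral medium should leave the β-alkoxy ketone and the silyl ether untouched.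

Step 14
Reactants: 23 nine-membered β-ketosulfone
Product: 24 nine-membered C7 ketone (1R,8R,9S,12R; 3E)
Conditions: SmI2 (2.5 equiv), THF/MeOH, −78 °C
Reagents that add atoms: none
Why: Reductive desulfonylation of the α-sulfonyl ketone by single-electron transfer, with protonation of the resulting enolate by methanol, erases the C6 centre without touching the β-alkoxy group, the alkenes or C8.

Step 15
Reactants: 24 nine-membered C7 ketone
Product: 26 C6=C7 enol triflate, via potassium enolate 25 (not isolated)
Conditions: KN(SiMe3)2 (1.1 equiv), THF, −78 °C; then PhNTf2 (1.2 equiv), −78 to −20 °C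
Reagents that add atoms: N-phenylbis(trifluoromethanesulfonimide), O=S(=O)(N(c1ccccc1)S(=O)(=O)C(F)(F)F)C(F)(F)F
Why: Kinetic deprotonation by the bulky amide at the unhindered C6 methylene rather than at the tertiary C8–H should give the enolate that is cis within the ring (a second trans alkene is not tolerated in a nine-membered ring), which is trapped on oxygen as the enol triflate with C8 untouched.

Step 16
Reactants: 26 C6=C7 enol triflate
Product: 27 C11 hydroxy enol triflate
Conditions: DDQ (1.3 equiv), CH2Cl2/pH 7 phosphate buffer (10:1), 0 °C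
Reagents that add atoms: none
Why: Oxidative cleavage of the PMB ether by hydride abstraction from the electron-rich benzylic position, to which the enol triflate, the silyl ether and the unactivated alkenes are inert.

Step 17
Reactants: 27 C11 hydroxy enol triflate
Product: 28 C1 TBS ether of the lactone (1R,8S,9S,12R; 3E,6E)
Conditions: Pd(PPh3)4 (10 mol %), CO (1 atm), n-Bu3N (3 equiv), LiCl (3 equiv), MeCN, 60 °C
Reagents that add atoms: carbon monoxide, [C-]#[O+]
Why: Carbonylative lactonisation of a hydroxy vinyl triflate: oxidative addition of zerovalent palladium at C7, CO insertion and capture of the acylpalladium by the C11 hydroxyl close the five-membered lactone (C10 from CO) with retention of the C6=C7 geometry.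

Step 18
Reactants: 28 TBS-protected lactone
Product: 29 C1 hydroxy lactone
Conditions: HF·pyridine, pyridine/THF, 0 °C to rt
Reagents that add atoms: none
Why: Fluoride-mediated desilylation under buffered, weakly acidic conditions avoids base-induced migration of the C6=C7 bond or epimerisation at C8.

Step 19
Reactants: 29 C1 hydroxy lactone
Product: 30 target acetate CNP0288725.2
Conditions: Ac2O, pyridine, DMAP (cat.), CH2Cl2, 0 °C to rt
Reagents that add atoms: acetic anhydride, CC(=O)OC(C)=O
Why: DMAP-catalysed O-acetylation of the secondary alcohol proceeds with retention at C1.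

**Compound list**

1 | (Z)-but-2-ene-1,4-diol | OC/C=C\CO | starting material
2 | (Z)-1,4-bis[(4-methoxybenzyl)oxy]but-2-ene | COc1ccc(COC/C=C\COCc2ccc(OC)cc2)cc1 | intermediate
3 | 3,5-bis{[(4-methoxybenzyl)oxy]methyl}-1,2,4-trioxolane (secondary ozonide, not isolated) | COc1ccc(COCC2OOC(COCc3ccc(OC)cc3)O2)cc1 | intermediate
4 | 2-[(4-methoxybenzyl)oxy]acetaldehyde | O=CCOCc1ccc(OC)cc1 | intermediate
5 | nitromethane | C[N+](=O)[O-] | starting material
6 | 1-[(4-methoxybenzyl)oxy]-3-nitropropan-2-ol (racemic) | OC(COCc1ccc(OC)cc1)C[N+](=O)[O-] | intermediate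
7 | 1-[(4-methoxybenzyl)oxy]-3-nitropropan-2-yl methanesulfonate (not isolated) | CS(=O)(=O)OC(COCc1ccc(OC)cc1)C[N+](=O)[O-] | intermediate
8 | 1-methoxy-4-({[(2E)-3-nitroprop-2-en-1-yl]oxy}methyl)benzene | O=[N+]([O-])/C=C/COCc1ccc(OC)cc1 | intermediate
9 | (R)-citronellal | O=CC[C@H](C)CCC=C(C)C | starting material
10 | (2S,3S)-3-{[(4-methoxybenzyl)oxy]methyl}-2-[(2R)-6-methylhept-5-en-2-yl]-4-nitrobutanal | O=C[C@@H]([C@H](C)CCC=C(C)C)[C@H](COCc1ccc(OC)cc1)C[N+](=O)[O-] | intermediate
11 | allenylboronic acid pinacol ester | C=C=CB1OC(C)(C)C(C)(C)O1 | starting material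
12 | nitro homopropargylic alcohol (C1 R, C8 S, C9 S, C12 R): C1 carbinol with CH2C≡CH, C9 side chain, C8 with CH2OPMB and CH2NO2 | O[C@H](CC#C)[C@@H]([C@H](C)CCC=C(C)C)[C@H](COCc1ccc(OC)cc1)C[N+](=O)[O-] | intermediate
13 | C1 TBS ether of 12 (C1 R, C8 S, C9 S, C12 R) | C[Si](C)(C(C)(C)C)O[C@H](CC#C)[C@@H]([C@H](C)CCC=C(C)C)[C@H](COCc1ccc(OC)cc1)C[N+](=O)[O-] | intermediate
14 | sodium nitronate of 13 (not isolated) | C[Si](C)(C(C)(C)C)O[C@H](CC#C)[C@@H]([C@H](C)CCC=C(C)C)[C@H](COCc1ccc(OC)cc1)C=[N+]([O-])[O-].[Na+] | intermediate
15 | C7 aldehyde (C1 R, C8 R, C9 S, C12 R) | C[Si](C)(C(C)(C)C)O[C@H](CC#C)[C@@H]([C@H](C)CCC=C(C)C)[C@H](COCc1ccc(OC)cc1)C=O | intermediate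
16 | methyl phenyl sulfone | CS(=O)(=O)c1ccccc1 | starting material
17 | [(phenylsulfonyl)methyl]lithium (not isolated) | [Li]CS(=O)(=O)c1ccccc1 | intermediate
18 | β-hydroxysulfone with C3≡C4 alkyne (C1 R, C8 R, C9 S, C12 R; C7 epimers) | C[Si](C)(C(C)(C)C)O[C@H](CC#C)[C@@H]([C@H](C)CCC=C(C)C)[C@H](COCc1ccc(OC)cc1)C(O)CS(=O)(=O)c1ccccc1 | intermediate
19 | (E)-C4 alkenyldimethylalane, C7 dimethylaluminium alkoxide (not isolated) | C[Si](C)(C(C)(C)C)O[C@H](C/C(C)=C/[Al](C)C)[C@@H]([C@H](C)CCC=C(C)C)[C@H](COCc1ccc(OC)cc1)C(O[Al](C)C)CS(=O)(=O)c1ccccc1 | intermediate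
20 | diol: (E)-C5 allylic alcohol, C7 carbinol, C6 sulfone | C[Si](C)(C(C)(C)C)O[C@H](C/C(C)=C/CO)[C@@H]([C@H](C)CCC=C(C)C)[C@H](COCc1ccc(OC)cc1)C(O)CS(=O)(=O)c1ccccc1 | intermediate
21 | C5 methyl carbonate, C7 carbinol | C[Si](C)(C(C)(C)C)O[C@H](C/C(C)=C/COC(=O)OC)[C@@H]([C@H](C)CCC=C(C)C)[C@H](COCc1ccc(OC)cc1)C(O)CS(=O)(=O)c1ccccc1 | intermediate
22 | acyclic β-ketosulfone with (E)-allylic methyl carbonate, C1 OTBS, C11 OPMB (C1 R, C8 R, C9 S, C12 R) | C[Si](C)(C(C)(C)C)O[C@H](C/C(C)=C/COC(=O)OC)[C@@H]([C@H](C)CCC=C(C)C)[C@H](COCc1ccc(OC)cc1)C(=O)CS(=O)(=O)c1ccccc1 | intermediate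
23 | nine-membered (E)-cycloalkenyl β-ketosulfone (C6 epimers) | C[Si](C)(C(C)(C)C)O[C@@H]1C/C(C)=C/CC(S(=O)(=O)c2ccccc2)C(=O)[C@@H](COCc2ccc(OC)cc2)[C@@H]1[C@H](C)CCC=C(C)C | intermediate
24 | nine-membered (E)-cycloalkenyl C7 ketone | C[Si](C)(C(C)(C)C)O[C@@H]1C/C(C)=C/CCC(=O)[C@@H](COCc2ccc(OC)cc2)[C@@H]1[C@H](C)CCC=C(C)C | intermediate
25 | potassium C6=C7 enolate of 24 (not isolated) | C[Si](C)(C(C)(C)C)O[C@@H]1C/C(C)=C/C/C=C(/[O-])[C@@H](COCc2ccc(OC)cc2)[C@@H]1[C@H](C)CCC=C(C)C.[K+] | intermediate
26 | C6=C7 enol triflate (cis within the ring), C11 OPMB | C[Si](C)(C(C)(C)C)O[C@@H]1C/C(C)=C/C/C=C(/OS(=O)(=O)C(F)(F)F)[C@@H](COCc2ccc(OC)cc2)[C@@H]1[C@H](C)CCC=C(C)C | intermediate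
27 | C11 hydroxy enol triflate | C[Si](C)(C(C)(C)C)O[C@@H]1C/C(C)=C/C/C=C(/OS(=O)(=O)C(F)(F)F)[C@@H](CO)[C@@H]1[C@H](C)CCC=C(C)C | intermediate
28 | C1 TBS ether of the bicyclic lactone (C1 R, C8 S, C9 S, C12 R) | C[Si](C)(C(C)(C)C)O[C@@H]1C/C(C)=C/C/C=C2/C(=O)OC[C@H]2[C@@H]1[C@H](C)CCC=C(C)C | intermediate
29 | C1 hydroxy bicyclic lactone | O[C@@H]1C/C(C)=C/C/C=C2/C(=O)OC[C@H]2[C@@H]1[C@H](C)CCC=C(C)C | intermediate
30 | CNP0288725.2, C1 acetate (C1 R, C8 S, C9 S, C12 R; 3E, 6E) | CC(=O)O[C@@H]1C/C(C)=C/C/C=C2/C(=O)OC[C@H]2[C@@H]1[C@H](C)CCC=C(C)C | target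

**Step count**

Total steps: 19. Longest linear sequence: 19 steps (1 to 30 through nitroalkene 8); 15 steps counted from (R)-citronellal 9.

**Steps most likely to fail**

1. Step 13 (palladium allyl macrocyclisation). What may go wrong: the allyl complex may equilibrate its geometry towards the less strained ring-cis isomer, lose a β-hydrogen to give a diene, or be alkylated intermolecularly, instead of closing to the strained (E)-cyclononene. Fallback, from 20 back to 23, without an allyl–metal intermediate: diol 20 is brominated selectively at the allylic hydroxyl with NBS/Me2S (Corey–Kim) to give allylic bromide F1. Dess–Martin oxidation of the C7 carbinol then gives bromo β-ketosulfone F2. Cs2CO3 in MeCN at high dilution closes the ring by direct SN2 displacement at C5, which cannot scramble the C3=C4 geometry, and should give 23.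

2. Step 8 (reductive Nef reaction). What may go wrong: the reduction may stall at the oxime, or the new α-branched β-alkoxy aldehyde may epimerise at C8 or lose PMB alcohol by β-elimination in the aqueous medium. Fallback, from 13 back to 15, in two separately controlled operations: the nitro group of 13 is reduced to aldoxime F3 with SnCl2/PhSH/Et3N. F3 is then cleaved by oxime exchange with aqueous glyoxylic acid (NaOAc buffer, rt) to release aldehyde 15 under near-neutral conditions.

3. Step 6 (catalytic asymmetric propargylation). What may go wrong: facial selectivity may be poor if the catalyst and the hindered, doubly α-branched aldehyde form a mismatched pair, so that the C1 epimer is formed in quantity. Fallback, from 10 back to 12, by stereochemical correction instead of catalyst control: 10 is treated with 11 and achiral diphenyl phosphate to give 12 together with its C1 epimer F4, which is separated by chromatography. F4 is inverted by Mitsunobu reaction (4-nitrobenzoic acid, PPh3, DIAD) to 4-nitrobenzoate F5, and methanolysis (K2CO3, MeOH) converts F5 into 12.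

**Further compounds**

F1 | step 13 | allylic bromide of 20 (C5 bromide, C7 carbinol) | C[Si](C)(C(C)(C)C)O[C@H](C/C(C)=C/CBr)[C@@H]([C@H](C)CCC=C(C)C)[C@H](COCc1ccc(OC)cc1)C(O)CS(=O)(=O)c1ccccc1
F2 | step 13 | bromo β-ketosulfone (C5 bromide, C7 ketone) | C[Si](C)(C(C)(C)C)O[C@H](C/C(C)=C/CBr)[C@@H]([C@H](C)CCC=C(C)C)[C@H](COCc1ccc(OC)cc1)C(=O)CS(=O)(=O)c1ccccc1
F3 | step 8 | C7 aldoxime of 15 | C[Si](C)(C(C)(C)C)O[C@H](CC#C)[C@@H]([C@H](C)CCC=C(C)C)[C@H](COCc1ccc(OC)cc1)C=NO
F4 | step 6 | C1 epimer of 12 (C1 S) | O[C@@H](CC#C)[C@@H]([C@H](C)CCC=C(C)C)[C@H](COCc1ccc(OC)cc1)C[N+](=O)[O-]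
F5 | step 6 | 4-nitrobenzoate of 12 (C1 R) | O=C(O[C@H](CC#C)[C@@H]([C@H](C)CCC=C(C)C)[C@H](COCc1ccc(OC)cc1)C[N+](=O)[O-])c1ccc(cc1)[N+](=O)[O-]
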